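**Retrosynthetic overview**
1. Target 21 ← global desilylation of 20 ← oxolane closure (benzylic O onto a primary tosylate, last ring formed) ← reduction of the γ-lactone in 17.
2. Key late coupling: anti-aldol of the enolate of lactone 15 with aryl aldehyde 6 (C–C bond to the exocyclic carbinol; sets two stereocentres).
3. Lactone 15 (first ring) ← ligand-controlled aryl transfer from the arylzinc of bromide 4 to aldehyde ester 11, then lactonisation.
4. 11 ← organocatalytic α-hydroxymethylation of methyl 4-oxobutanoate; 4 and 6 ← catechol (O-methylation, bromination, silylation, Grignard formylation).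
5. Ring order: γ-butyrolactone (step 8) → opened (step 10) → oxolane (step 11).

Assumption: descriptors follow the target SMILES (2R,3S,4R on the oxolane, R at the carbinol); chiral ligands, organocatalysts, auxiliaries and silylating agents are treated as reagents.

**Step 1**
Reactants: 1 catechol (benzene-1,2-diol)
Product: 2 guaiacol (2-methoxyphenol)
Conditions: MeI (1.0 equiv), K2CO3 (1.0 equiv), acetone, reflux
Reagents that add atoms: iodomethane, CI
Why: Williamson mono-O-methylation of one phenoxide; veratrole and unreacted 1 are removed by base extraction and distillation.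

**Step 2**
Reactants: 2 guaiacol
Product: 3 4-bromo-2-methoxyphenol
Conditions: NBS (1.0 equiv), DMF, 0 °C
Reagents that add atoms: N-bromosuccinimide, BrN1C(=O)CCC1=O
Why: Electrophilic aromatic bromination goes para to the free OH, the strongest director.

**Step 3**
Reactants: 3 4-bromo-2-methoxyphenol
Product: 4 (4-bromo-2-methoxyphenoxy)triisopropylsilane
Conditions: i-Pr3SiCl, imidazole, DMF, 23 °C
Reagents that add atoms: chlorotriisopropylsilane, CC(C)[Si](Cl)(C(C)C)C(C)C
Why: O-silylation of the phenol gives a base- and hydride-stable aryl silyl ether.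

**Step 4**
Reactants: 4 (4-bromo-2-methoxyphenoxy)triisopropylsilane
Product: 6 3-methoxy-4-(triisopropylsilyloxy)benzaldehyde, via arylmagnesium bromide 5 (not isolated)
Conditions: Mg turnings (I2 crystal), THF, 45 °C; DMF, 0 °C; then H2O
Reagents that add atoms: N,N-dimethylformamide, CN(C)C=O
Why: Magnesium insertion into the aryl bromide gives the Grignard reagent, which is formylated with DMF (Bouveault aldehyde synthesis); the aryl silyl ether is inert to the Grignard reagent.

**Step 5**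
Reactants: 7 methyl pent-4-enoate
Product: 9 methyl 4-oxobutanoate, via ozonide 8 (not isolated)
Conditions: O3, CH2Cl2, −78 °C; then Me2S, −78 to 23 °C
Reagents that add atoms: ozone, [O-][O+]=O
Why: Ozonolysis with reductive work-up gives the aldehyde ester fresh and free of oligomers.

**Step 6**
Reactants: 9 methyl 4-oxobutanoate
Product: 10 methyl (3S)-3-formyl-4-hydroxybutanoate
Conditions: aq. HCHO (37 %), (R)-2-[diphenyl(trimethylsilyloxy)methyl]pyrrolidine (10 mol %), pH 7 phosphate buffer, toluene, 23 °C; extractive work-up, used crude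
Reagents that add atoms: formaldehyde, C=O
Why: Enamine-catalysed α-hydroxymethylation (cross-aldol with formaldehyde); the diaryl(silyloxy)methyl group shields one face of the E-enamine, so formaldehyde adds from the open face and sets the S centre.

**Step 7**
Reactants: 10 methyl (3S)-3-formyl-4-hydroxybutanoate
Product: 11 methyl (3S)-3-formyl-4-(triisopropylsilyloxy)butanoate
Conditions: i-Pr3SiCl, imidazole, CH2Cl2, 0 °C
Reagents that add atoms: chlorotriisopropylsilane, CC(C)[Si](Cl)(C(C)C)C(C)C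
Why: Silylation of the primary alcohol under mild base blocks retro-aldol and dehydration and leaves the α-stereocentre untouched.

**Step 8**
Reactants: 4 (4-bromo-2-methoxyphenoxy)triisopropylsilane; 11 methyl (3S)-3-formyl-4-(triisopropylsilyloxy)butanoate
Product: 15 (4S,5R)-5-[3-methoxy-4-(triisopropylsilyloxy)phenyl]-4-[(triisopropylsilyloxy)methyl]oxolan-2-one, via aryllithium 12 (not isolated), via arylzinc 13 (not isolated), via hydroxy ester 14 (not isolated)
Conditions: 4, n-BuLi, t-BuOMe, −78 °C; ZnCl2; n-BuLi; Et2NCH2CH2NEt2; (2S)-(−)-3-exo-morpholinoisoborneol (5 mol %), 11, toluene, 0 °C; then H2O; PPTS (cat.), toluene, 50 °C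
Reagents that add atoms: none
Why: After bromine–lithium exchange and transmetalation, amino-alcohol-catalysed asymmetric aryl transfer from the mixed aryl(butyl)zinc to the Si face of the aldehyde sets the benzylic centre R (both α-arms are CH2X groups, so substrate bias is small and the ligand decides), and the γ-hydroxy ester lactonises to the trans lactone.

**Step 9**
Reactants: 15 (4S,5R)-5-[3-methoxy-4-(triisopropylsilyloxy)phenyl]-4-[(triisopropylsilyloxy)methyl]oxolan-2-one; 6 3-methoxy-4-(triisopropylsilyloxy)benzaldehyde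
Product: 17 (3S,4S,5R)-3-{(R)-hydroxy[3-methoxy-4-(triisopropylsilyloxy)phenyl]methyl}-5-[3-methoxy-4-(triisopropylsilyloxy)phenyl]-4-[(triisopropylsilyloxy)methyl]oxolan-2-one, via lithium enolate 16 (not isolated)
Conditions: LiN(SiMe3)2, THF, −78 °C; then 6, −78 °C; AcOH quench at −78 °C
Reagents that add atoms: none
Why: Aldol addition of the ring-locked E(O) lactone enolate: the aldehyde attacks trans to the C-4 substituent (sets C-3) and the closed Zimmerman–Traxler transition state gives the anti, R carbinol (expected about 4:1 over the syn epimer, separated by chromatography).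

**Step 10**
Reactants: 17 (aldol lactone)
Product: 18 (1R,2R,3S,4R)-2-(hydroxymethyl)-1,4-bis[3-methoxy-4-(triisopropylsilyloxy)phenyl]-3-[(triisopropylsilyloxy)methyl]butane-1,4-diol
Conditions: LiAlH4, THF, −20 to 0 °C; then H2O, aq. NaOH
Reagents that add atoms: none
Why: Hydride reduction of the lactone to the 1,4-diol is faster than retro-aldol at low temperature and touches no stereocentre.

**Step 11**
Reactants: 18 (triol)
Product: 20 (R)-[3-methoxy-4-(triisopropylsilyloxy)phenyl]{(3R,4S,5R)-5-[3-methoxy-4-(triisopropylsilyloxy)phenyl]-4-[(triisopropylsilyloxy)methyl]oxolan-3-yl}methanol, via monotosylate 19 (not isolated)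
Conditions: TsCl (1.1 equiv), pyridine, 0 to 40 °C
Reagents that add atoms: none
Why: Selective sulfonylation of the only primary hydroxyl, then 5-exo-tet Williamson closure by the 1,4-related benzylic hydroxyl with retention (its C–O bond is not broken); the other carbinol could only form an oxetane and stays free.

**Step 12**
Reactants: 20 (tris-silyl ether)
Product: 21 4-[(2R,3S,4R)-4-[(R)-hydroxy(4-hydroxy-3-methoxyphenyl)methyl]-3-(hydroxymethyl)oxolan-2-yl]-2-methoxyphenol (CNP0236765.5)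
Conditions: Bu4NF (3.5 equiv), AcOH (3.5 equiv), THF, 0 to 23 °C
Reagents that add atoms: none
Why: Fluoride cleaves all three Si–O bonds, and the acetic acid buffer keeps the p-hydroxybenzylic alcohol and ether from ionising to quinone methides.

**Compound list**
1 | catechol (benzene-1,2-diol) | Oc1ccccc1O | starting material
2 | guaiacol (2-methoxyphenol) | COc1ccccc1O | intermediate
3 | 4-bromo-2-methoxyphenol | COc1cc(Br)ccc1O | intermediate
4 | (4-bromo-2-methoxyphenoxy)triisopropylsilane | COc1cc(Br)ccc1O[Si](C(C)C)(C(C)C)C(C)C | intermediate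
5 | [3-methoxy-4-(triisopropylsilyloxy)phenyl]magnesium bromide | Br[Mg]c1ccc(O[Si](C(C)C)(C(C)C)C(C)C)c(OC)c1 | intermediate
6 | 3-methoxy-4-(triisopropylsilyloxy)benzaldehyde | COc1cc(C=O)ccc1O[Si](C(C)C)(C(C)C)C(C)C | intermediate
7 | methyl pent-4-enoate | COC(=O)CCC=C | starting material
8 | methyl 3-(1,2,4-trioxolan-3-yl)propanoate (ozonide) | COC(=O)CCC1OCOO1 | intermediate
9 | methyl 4-oxobutanoate | COC(=O)CCC=O | intermediate
10 | methyl (3S)-3-formyl-4-hydroxybutanoate | O=C[C@@H](CC(=O)OC)CO | intermediate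
11 | methyl (3S)-3-formyl-4-(triisopropylsilyloxy)butanoate | O=C[C@@H](CC(=O)OC)CO[Si](C(C)C)(C(C)C)C(C)C | intermediate
12 | [3-methoxy-4-(triisopropylsilyloxy)phenyl]lithium | [Li]c1ccc(O[Si](C(C)C)(C(C)C)C(C)C)c(OC)c1 | intermediate
13 | butyl[3-methoxy-4-(triisopropylsilyloxy)phenyl]zinc | CCCC[Zn]c1ccc(O[Si](C(C)C)(C(C)C)C(C)C)c(OC)c1 | intermediate
14 | methyl (3S,4R)-4-hydroxy-4-[3-methoxy-4-(triisopropylsilyloxy)phenyl]-3-[(triisopropylsilyloxy)methyl]butanoate | O[C@@H](c1ccc(O[Si](C(C)C)(C(C)C)C(C)C)c(OC)c1)[C@@H](CC(=O)OC)CO[Si](C(C)C)(C(C)C)C(C)C | intermediate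
15 | (4S,5R)-5-[3-methoxy-4-(triisopropylsilyloxy)phenyl]-4-[(triisopropylsilyloxy)methyl]oxolan-2-one | O=C1C[C@@H](CO[Si](C(C)C)(C(C)C)C(C)C)[C@H](c2ccc(O[Si](C(C)C)(C(C)C)C(C)C)c(OC)c2)O1 | intermediate
16 | lithium (4S,5R)-5-[3-methoxy-4-(triisopropylsilyloxy)phenyl]-4-[(triisopropylsilyloxy)methyl]-4,5-dihydrofuran-2-olate | [Li]OC1=C[C@@H](CO[Si](C(C)C)(C(C)C)C(C)C)[C@H](c2ccc(O[Si](C(C)C)(C(C)C)C(C)C)c(OC)c2)O1 | intermediate
17 | (3S,4S,5R)-3-{(R)-hydroxy[3-methoxy-4-(triisopropylsilyloxy)phenyl]methyl}-5-[3-methoxy-4-(triisopropylsilyloxy)phenyl]-4-[(triisopropylsilyloxy)methyl]oxolan-2-one | COc1cc([C@H](O)[C@H]2C(=O)O[C@@H](c3ccc(O[Si](C(C)C)(C(C)C)C(C)C)c(OC)c3)[C@@H]2CO[Si](C(C)C)(C(C)C)C(C)C)ccc1O[Si](C(C)C)(C(C)C)C(C)C | intermediate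
18 | (1R,2R,3S,4R)-2-(hydroxymethyl)-1,4-bis[3-methoxy-4-(triisopropylsilyloxy)phenyl]-3-[(triisopropylsilyloxy)methyl]butane-1,4-diol | COc1cc([C@H](O)[C@@H](CO)[C@@H](CO[Si](C(C)C)(C(C)C)C(C)C)[C@@H](O)c2ccc(O[Si](C(C)C)(C(C)C)C(C)C)c(OC)c2)ccc1O[Si](C(C)C)(C(C)C)C(C)C | intermediate
19 | [(1R,2R,3S,4R)-1,4-dihydroxy-1,4-bis[3-methoxy-4-(triisopropylsilyloxy)phenyl]-3-[(triisopropylsilyloxy)methyl]butan-2-yl]methyl 4-methylbenzenesulfonate | COc1cc([C@H](O)[C@@H](COS(=O)(=O)c3ccc(C)cc3)[C@@H](CO[Si](C(C)C)(C(C)C)C(C)C)[C@@H](O)c2ccc(O[Si](C(C)C)(C(C)C)C(C)C)c(OC)c2)ccc1O[Si](C(C)C)(C(C)C)C(C)C | intermediate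
20 | (R)-[3-methoxy-4-(triisopropylsilyloxy)phenyl]{(3R,4S,5R)-5-[3-methoxy-4-(triisopropylsilyloxy)phenyl]-4-[(triisopropylsilyloxy)methyl]oxolan-3-yl}methanol | COc1cc([C@H](O)[C@H]2CO[C@@H](c3ccc(O[Si](C(C)C)(C(C)C)C(C)C)c(OC)c3)[C@@H]2CO[Si](C(C)C)(C(C)C)C(C)C)ccc1O[Si](C(C)C)(C(C)C)C(C)C | intermediate
21 | 4-[(2R,3S,4R)-4-[(R)-hydroxy(4-hydroxy-3-methoxyphenyl)methyl]-3-(hydroxymethyl)oxolan-2-yl]-2-methoxyphenol | COc1cc([C@H](O)[C@H]2CO[C@@H](c3ccc(O)c(OC)c3)[C@@H]2CO)ccc1O | target

**Total step count:** 12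
**Longest linear sequence:** 8 steps (for example steps 1, 2, 3, 8, 9, 10, 11, 12; the branches through 6 and through 7 are also 8).

**Steps most likely to fail, with fallbacks**

Step 6 (organocatalytic hydroxymethylation: the β-hydroxy aldehyde is labile and its ee on this substrate is untested). The fallback sets out from aldehyde 6 and comes back at lactone 15; it replaces organocatalysis plus aryl transfer by an auxiliary-controlled syn-aldol. Succinic anhydride is opened with methanol to 4-methoxy-4-oxobutanoic acid F1. Activation with t-BuCOCl/Et3N (mixed anhydride) and reaction with lithiated (R)-4-benzyl-1,3-oxazolidin-2-one gives methyl 4-[(4R)-4-benzyl-2-oxo-1,3-oxazolidin-3-yl]-4-oxobutanoate F2. Enolisation with Bu2BOTf/i-Pr2NEt and addition of 6 give the syn-aldol adduct methyl (3R,4R)-3-{[(4R)-4-benzyl-2-oxo-1,3-oxazolidin-3-yl]carbonyl}-4-hydroxy-4-[3-methoxy-4-(triisopropylsilyloxy)phenyl]butanoate F3. This closes onto its methyl ester to the trans lactone imide (4R)-4-benzyl-3-{[(2R,3R)-2-[3-methoxy-4-(triisopropylsilyloxy)phenyl]-5-oxooxolan-3-yl]carbonyl}-1,3-oxazolidin-2-one F4. NaBH4 in THF/H2O removes the auxiliary reductively without touching the lactone, giving (4S,5R)-4-(hydroxymethyl)-5-[3-methoxy-4-(triisopropylsilyloxy)phenyl]oxolan-2-one F5. Silylation with i-Pr3SiOTf/2,6-lutidine gives 15.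

Step 8 (ligand-controlled aryl transfer to an α-branched, epimerisable aldehyde). The fallback sets out from bromide 4 and aldehyde 11 and comes back at 15; it uses thermodynamic instead of catalyst control. Arylmagnesium bromide 5, made from 4 as in step 4, is added to 11 in THF at −78 °C without any chiral ligand. This gives hydroxy ester 14 together with its carbinol epimer methyl (3S,4S)-4-hydroxy-4-[3-methoxy-4-(triisopropylsilyloxy)phenyl]-3-[(triisopropylsilyloxy)methyl]butanoate F6. Mildly acidic work-up (PPTS, toluene, 50 °C) lactonises both, to 15 and to its C-5 epimer (4S,5S)-5-[3-methoxy-4-(triisopropylsilyloxy)phenyl]-4-[(triisopropylsilyloxy)methyl]oxolan-2-one F7. Stirring the mixture with CF3CO2H in CH2Cl2 at 0 °C reversibly ionises the electron-rich benzylic C–O bond and funnels the cis isomer into the more stable trans lactone 15.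

Step 9 (carbinol selectivity of the lithium aldol). The fallback sets out from lactone 15 and arylmagnesium bromide 5 (made from bromide 4 as in step 4) and comes back at 17; it sets the carbinol by ketone reduction instead of by the aldol. Arylmagnesium bromide 5 is added to excess ClCO2Me at −78 °C to give methyl 3-methoxy-4-(triisopropylsilyloxy)benzoate F8. Claisen acylation of enolate 16 (from 15 with 2.2 equiv LiN(SiMe3)2) with F8 gives (3S,4S,5R)-3-[3-methoxy-4-(triisopropylsilyloxy)benzoyl]-5-[3-methoxy-4-(triisopropylsilyloxy)phenyl]-4-[(triisopropylsilyloxy)methyl]oxolan-2-one F9, trans at C-3 by equilibration of the 1,3-dicarbonyl. Reduction with KBH(s-Bu)3 in THF at −78 °C (non-chelating, hydride anti to the lactone carbonyl) is expected to give the anti alcohol 17; if it gave the syn carbinol instead, the hydride would have to be changed.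

**Further compounds**
F1 | step 6 | 4-methoxy-4-oxobutanoic acid | COC(=O)CCC(O)=O
F2 | step 6 | methyl 4-[(4R)-4-benzyl-2-oxo-1,3-oxazolidin-3-yl]-4-oxobutanoate | COC(=O)CCC(=O)N1[C@H](Cc2ccccc2)COC1=O
F3 | step 6 | methyl (3R,4R)-3-{[(4R)-4-benzyl-2-oxo-1,3-oxazolidin-3-yl]carbonyl}-4-hydroxy-4-[3-methoxy-4-(triisopropylsilyloxy)phenyl]butanoate | O[C@@H](c1ccc(O[Si](C(C)C)(C(C)C)C(C)C)c(OC)c1)[C@@H](CC(=O)OC)C(=O)N2[C@H](Cc3ccccc3)COC2=O
F4 | step 6 | (4R)-4-benzyl-3-{[(2R,3R)-2-[3-methoxy-4-(triisopropylsilyloxy)phenyl]-5-oxooxolan-3-yl]carbonyl}-1,3-oxazolidin-2-one | O=C1C[C@@H](C(=O)N2[C@H](Cc3ccccc3)COC2=O)[C@H](c4ccc(O[Si](C(C)C)(C(C)C)C(C)C)c(OC)c4)O1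
F5 | step 6 | (4S,5R)-4-(hydroxymethyl)-5-[3-methoxy-4-(triisopropylsilyloxy)phenyl]oxolan-2-one | O=C1C[C@@H](CO)[C@H](c2ccc(O[Si](C(C)C)(C(C)C)C(C)C)c(OC)c2)O1
F6 | step 8 | methyl (3S,4S)-4-hydroxy-4-[3-methoxy-4-(triisopropylsilyloxy)phenyl]-3-[(triisopropylsilyloxy)methyl]butanoate | O[C@H](c1ccc(O[Si](C(C)C)(C(C)C)C(C)C)c(OC)c1)[C@@H](CC(=O)OC)CO[Si](C(C)C)(C(C)C)C(C)C
F7 | step 8 | (4S,5S)-5-[3-methoxy-4-(triisopropylsilyloxy)phenyl]-4-[(triisopropylsilyloxy)methyl]oxolan-2-one | O=C1C[C@@H](CO[Si](C(C)C)(C(C)C)C(C)C)[C@@H](c2ccc(O[Si](C(C)C)(C(C)C)C(C)C)c(OC)c2)O1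
F8 | step 9 | methyl 3-methoxy-4-(triisopropylsilyloxy)benzoate | COC(=O)c1ccc(O[Si](C(C)C)(C(C)C)C(C)C)c(OC)c1
F9 | step 9 | (3S,4S,5R)-3-[3-methoxy-4-(triisopropylsilyloxy)benzoyl]-5-[3-methoxy-4-(triisopropylsilyloxy)phenyl]-4-[(triisopropylsilyloxy)methyl]oxolan-2-one | COc1cc(C(=O)[C@H]2C(=O)O[C@@H](c3ccc(O[Si](C(C)C)(C(C)C)C(C)C)c(OC)c3)[C@@H]2CO[Si](C(C)C)(C(C)C)C(C)C)ccc1O[Si](C(C)C)(C(C)C)C(C)C
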